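**Plan**
- Retrosynthesis: after removal of the two silyl groups of indole A, the main cut is N1–C7a of indole B, leading back to a 2,2-diaryl-2H-azirine whose quaternary carbon becomes C3 of indole B.
- Enabling feature: C6 of indole B is para to C3a, so its benzenoid ring is a 4-prenylphenyl group with two equivalent ortho C–H carbons. Ring C (the tetramethoxybenzene) has methoxy groups on both carbons ortho to the same attachment point and offers no ortho hydrogen.
- Further cuts: azirine to vinyl azide, to alkenyl boronate, to diaryl ketone (C=C by boron-Wittig). The ketone comes from a ring C aryllithium plus 4-prenylbenzaldehyde, and the ring C–indole A C3 bond from a Negishi coupling.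
- Forward order: indole A is bought and protected, ring C is attached, the prenylphenyl ketone is built on ring C, the azirine is made, the pyrrole ring of indole B closes last, then desilylation.
- Stereochemistry: the target has no stereocentre. The carbinol and the azirine are racemic and lose their stereocentres, and alkene geometry is irrelevant.

Key step: step 10

Remark on the chemistry: the alkenyl boronate and the vinyl azide of steps 7 and 8 are assumed to be usable as E/Z mixtures, because both isomers give the same racemic azirine. Abbreviations: TIPS = triisopropylsilyl, prenyl = 3-methylbut-2-en-1-yl, Bpin = 4,4,5,5-tetramethyl-1,3,2-dioxaborolan-2-yl.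

**Route**

Step 1
Reactants: 1 5-hydroxyindole
Product: 2 1-(triisopropylsilyl)-5-(triisopropylsilyloxy)indole
Conditions: NaH (2.5 equiv), TIPSCl (2.3 equiv), THF/DMF, 0 °C to rt
Reagents that add atoms: triisopropylsilyl chloride, CC(C)[Si](Cl)(C(C)C)C(C)C
Why: NaH should form the phenoxide/indolide dianion, which TIPSCl silylates on oxygen and nitrogen, giving two groups that tolerate organolithium reagents and a bulky N-substituent that shields C2.

Step 2
Reactants: 2 1-(triisopropylsilyl)-5-(triisopropylsilyloxy)indole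
Product: 3 3-bromo-1-(triisopropylsilyl)-5-(triisopropylsilyloxy)indole
Conditions: NBS (1.0 equiv), THF, −78 °C
Reagents that add atoms: N-bromosuccinimide, O=C1CCC(=O)N1Br
Why: Electrophilic aromatic bromination of an N-silylindole with NBS should occur at C3, the most nucleophilic carbon, while the N-TIPS group blocks C2.

Step 3
Reactants: 4 1,2,4,5-tetramethoxybenzene; 3 3-bromo-1-(triisopropylsilyl)-5-(triisopropylsilyloxy)indole
Product: 7 3-(2,3,5,6-tetramethoxyphenyl)-1-(triisopropylsilyl)-5-(triisopropylsilyloxy)indole, via 2,3,5,6-tetramethoxyphenyllithium 5 (not isolated), via (2,3,5,6-tetramethoxyphenyl)zinc chloride 6 (not isolated)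
Conditions: 4, n-BuLi, THF, 0 °C; ZnCl2, 0 °C to rt; then 3, Pd2(dba)3 (2 mol %), RuPhos (2-dicyclohexylphosphino-2',6'-diisopropoxybiphenyl, 8 mol %), THF, 65 °C
Reagents that add atoms: none
Why: Directed ortho-metalation between two methoxy groups, transmetalation to zinc and Negishi coupling under a bulky biarylphosphine-ligated zerovalent palladium catalyst is an established way to join di-ortho-substituted arylzinc reagents to heteroaryl bromides.

Step 4
Reactants: 8 4-bromobenzaldehyde; 9 tributyl(3-methylbut-2-en-1-yl)stannane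
Product: 10 4-(3-methylbut-2-en-1-yl)benzaldehyde
Conditions: Pd(PPh3)4 (5 mol %), DMF, 100 °C
Reagents that add atoms: none
Why: Stille coupling of an aryl bromide with a prenylstannane tolerates the aldehyde and should give the linear prenyl arene, because C–C reductive elimination takes place at the less substituted allyl terminus.

Step 5
Reactants: 7 3-(2,3,5,6-tetramethoxyphenyl)-1-(triisopropylsilyl)-5-(triisopropylsilyloxy)indole; 10 4-(3-methylbut-2-en-1-yl)benzaldehyde
Product: 12 (4-prenylphenyl){2,3,5,6-tetramethoxy-4-[1-TIPS-5-(TIPS-oxy)indol-3-yl]phenyl}methanol (racemic), via [2,3,5,6-tetramethoxy-4-(1-TIPS-5-TIPSO-indol-3-yl)phenyl]lithium 11 (not isolated)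
Conditions: n-BuLi (1.1 equiv), TMEDA, THF, 0 °C; then 10, −78 °C to rt; H2O
Reagents that add atoms: none
Why: The only remaining ring C hydrogen lies between two methoxy groups and should be removed by directed ortho-metalation (indole C2 is shielded by N-TIPS), and 1,2-addition of the aryllithium to the aldehyde gives the carbinol, whose stereocentre forms without control and is removed in step 6.

Step 6
Reactants: 12 (4-prenylphenyl){2,3,5,6-tetramethoxy-4-[1-TIPS-5-(TIPS-oxy)indol-3-yl]phenyl}methanol (racemic)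
Product: 13 (4-prenylphenyl){2,3,5,6-tetramethoxy-4-[1-TIPS-5-(TIPS-oxy)indol-3-yl]phenyl}methanone
Conditions: Dess–Martin periodinane, CH2Cl2, rt
Reagents that add atoms: none
Why: Dess–Martin oxidation of a doubly benzylic secondary alcohol is mild enough to leave the prenyl alkene, both silyl groups and the indole untouched.

Step 7
Reactants: 13 (4-prenylphenyl){2,3,5,6-tetramethoxy-4-[1-TIPS-5-(TIPS-oxy)indol-3-yl]phenyl}methanone; 14 bis(pinacolatoboryl)methane
Product: 16 2-{2-(4-prenylphenyl)-2-[2,3,5,6-tetramethoxy-4-(1-TIPS-5-TIPSO-indol-3-yl)phenyl]ethenyl}-Bpin (E/Z mixture), via lithio-bis(pinacolatoboryl)methane 15 (not isolated)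
Conditions: 14 (1.6 equiv), LiTMP (1.5 equiv), THF, 0 °C; then 13, −78 °C to rt
Reagents that add atoms: none
Why: In this boron-Wittig olefination the α-boryl carbanion should add to the non-enolisable diaryl ketone and the β-alkoxy boronate should collapse by B–O elimination to the alkenyl boronate, as is known for benzophenone-type ketones; the alkene geometry does not matter.

Step 8
Reactants: 16 2-{2-(4-prenylphenyl)-2-[2,3,5,6-tetramethoxy-4-(1-TIPS-5-TIPSO-indol-3-yl)phenyl]ethenyl}-Bpin (E/Z mixture)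
Product: 17 3-{4-[2-azido-1-(4-prenylphenyl)ethenyl]-2,3,5,6-tetramethoxyphenyl}-1-TIPS-5-(TIPS-oxy)indole (E/Z mixture)
Conditions: NaN3 (2 equiv), Cu(OAc)2 (20 mol %), MeOH/THF, air, rt, dark
Reagents that add atoms: sodium azide, [N-]=[N+]=[N-].[Na+]
Why: Chan–Lam-type copper-catalysed azidation of alkenylboron compounds proceeds by boron-to-copper transmetalation and C–N reductive elimination from a trivalent copper azide, with air reoxidising the copper, under conditions that spare the silyl groups and the prenyl alkene.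

Step 9
Reactants: 17 3-{4-[2-azido-1-(4-prenylphenyl)ethenyl]-2,3,5,6-tetramethoxyphenyl}-1-TIPS-5-(TIPS-oxy)indole (E/Z mixture)
Product: 18 2-(4-prenylphenyl)-2-[2,3,5,6-tetramethoxy-4-(1-TIPS-5-TIPSO-indol-3-yl)phenyl]-2H-azirine (racemic)
Conditions: toluene, 80 °C, until N2 evolution ends
Reagents that add atoms: none
Why: Terminal vinyl azides lose dinitrogen on mild heating and close to 3-unsubstituted 2H-azirines, so both alkene isomers should converge on one azirine whose quaternary stereocentre forms racemic and is erased in step 10.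

Step 10
Reactants: 18 2-(4-prenylphenyl)-2-[2,3,5,6-tetramethoxy-4-(1-TIPS-5-TIPSO-indol-3-yl)phenyl]-2H-azirine (racemic)
Product: 19 3-[2,3,5,6-tetramethoxy-4-(6-prenyl-1H-indol-3-yl)phenyl]-1-TIPS-5-(TIPS-oxy)indole
Conditions: Rh2(O2CCF3)4 (5 mol %), 1,2-dichloroethane, rt to 40 °C
Reagents that add atoms: none
Why: The Lewis-acidic dirhodium carboxylate should bind the azirine nitrogen and break the strained C2–N single bond, giving a rhodium-bound 2,2-diarylvinyl nitrenoid with nitrogen on the former C3–H carbon. The nitrogen then bonds to an ortho carbon of the 4-prenylphenyl ring in a five-atom electrocyclisation (N, the two former azirine carbons, the ipso and the ortho carbon), which forms N1–C7a and closes the pyrrole ring of indole B; a 1,5-hydrogen shift from C7a to nitrogen restores aromaticity and releases the catalyst. The closest known reaction type is the Rh2(O2CCF3)4- or FeCl2-catalysed isomerisation of 2-aryl-2H-azirines to indoles, and the uncatalysed thermal version is documented for 2,2-diaryl-2H-azirines. No stereocentre is formed, and the stereocentre of racemic 18 vanishes as its carbon becomes C3 of the indole. Two selectivities are needed, ring choice and site choice: ring C has methoxy groups on both ortho carbons, so closure there cannot rearomatise and is unproductive, while the two ortho C–H carbons of the para-substituted ring are equivalent, so a single indole with prenyl at C6 should result. The competing 1,2-hydrogen shift of the nitrenoid to a ketenimine and on to a diarylacetonitrile should be held back by running the catalysed reaction near room temperature.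

Step 11
Reactants: 19 3-[2,3,5,6-tetramethoxy-4-(6-prenyl-1H-indol-3-yl)phenyl]-1-TIPS-5-(TIPS-oxy)indole
Product: 20 3-[2,3,5,6-tetramethoxy-4-(6-prenyl-1H-indol-3-yl)phenyl]-1H-indol-5-ol (target)
Conditions: TBAF (2.5 equiv), THF, 0 °C, argon; then H2O
Reagents that add atoms: none
Why: Fluoride cleaves both the N–Si and the aryl O–Si bond in one desilylation, and the low temperature and exclusion of air protect the oxidation-prone 5-hydroxyindole.

**Compound list**

1 | 5-hydroxyindole | Oc1ccc2[nH]ccc2c1 | starting material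
2 | 1-(triisopropylsilyl)-5-(triisopropylsilyloxy)indole | CC(C)[Si](C(C)C)(C(C)C)Oc1ccc2c(c1)ccn2[Si](C(C)C)(C(C)C)C(C)C | intermediate
3 | 3-bromo-1-(triisopropylsilyl)-5-(triisopropylsilyloxy)indole | CC(C)[Si](C(C)C)(C(C)C)Oc1ccc2c(c1)c(Br)cn2[Si](C(C)C)(C(C)C)C(C)C | intermediate
4 | 1,2,4,5-tetramethoxybenzene | COc1cc(OC)c(OC)cc1OC | starting material
5 | 2,3,5,6-tetramethoxyphenyllithium | [Li]c1c(OC)c(OC)cc(OC)c1OC | intermediate (not isolated)
6 | (2,3,5,6-tetramethoxyphenyl)zinc chloride | Cl[Zn]c1c(OC)c(OC)cc(OC)c1OC | intermediate (not isolated)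
7 | 3-(2,3,5,6-tetramethoxyphenyl)-1-(triisopropylsilyl)-5-(triisopropylsilyloxy)indole | COc1cc(OC)c(OC)c(-c2cn([Si](C(C)C)(C(C)C)C(C)C)c3ccc(O[Si](C(C)C)(C(C)C)C(C)C)cc23)c1OC | intermediate
8 | 4-bromobenzaldehyde | O=Cc1ccc(Br)cc1 | starting material
9 | tributyl(3-methylbut-2-en-1-yl)stannane | CCCC[Sn](CCCC)(CCCC)CC=C(C)C | starting material
10 | 4-(3-methylbut-2-en-1-yl)benzaldehyde | O=Cc1ccc(CC=C(C)C)cc1 | intermediate
11 | [2,3,5,6-tetramethoxy-4-(1-TIPS-5-TIPSO-indol-3-yl)phenyl]lithium | [Li]c1c(OC)c(OC)c(-c2cn([Si](C(C)C)(C(C)C)C(C)C)c3ccc(O[Si](C(C)C)(C(C)C)C(C)C)cc23)c(OC)c1OC | intermediate (not isolated)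
12 | (4-prenylphenyl){2,3,5,6-tetramethoxy-4-[1-TIPS-5-(TIPS-oxy)indol-3-yl]phenyl}methanol, racemic | OC(c1ccc(CC=C(C)C)cc1)c1c(OC)c(OC)c(-c2cn([Si](C(C)C)(C(C)C)C(C)C)c3ccc(O[Si](C(C)C)(C(C)C)C(C)C)cc23)c(OC)c1OC | intermediate
13 | (4-prenylphenyl){2,3,5,6-tetramethoxy-4-[1-TIPS-5-(TIPS-oxy)indol-3-yl]phenyl}methanone | O=C(c1ccc(CC=C(C)C)cc1)c1c(OC)c(OC)c(-c2cn([Si](C(C)C)(C(C)C)C(C)C)c3ccc(O[Si](C(C)C)(C(C)C)C(C)C)cc23)c(OC)c1OC | intermediate
14 | bis(pinacolatoboryl)methane | CC1(C)OB(CB2OC(C)(C)C(C)(C)O2)OC1(C)C | starting material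
15 | lithio-bis(pinacolatoboryl)methane | [Li]C(B1OC(C)(C)C(C)(C)O1)B1OC(C)(C)C(C)(C)O1 | intermediate (not isolated)
16 | 2-{2-(4-prenylphenyl)-2-[2,3,5,6-tetramethoxy-4-(1-TIPS-5-TIPSO-indol-3-yl)phenyl]ethenyl}-Bpin, E/Z mixture | CC1(C)OB(C=C(c2ccc(CC=C(C)C)cc2)c2c(OC)c(OC)c(-c3cn([Si](C(C)C)(C(C)C)C(C)C)c4ccc(O[Si](C(C)C)(C(C)C)C(C)C)cc34)c(OC)c2OC)OC1(C)C | intermediate
17 | 3-{4-[2-azido-1-(4-prenylphenyl)ethenyl]-2,3,5,6-tetramethoxyphenyl}-1-TIPS-5-(TIPS-oxy)indole, E/Z mixture | [N-]=[N+]=NC=C(c1ccc(CC=C(C)C)cc1)c1c(OC)c(OC)c(-c2cn([Si](C(C)C)(C(C)C)C(C)C)c3ccc(O[Si](C(C)C)(C(C)C)C(C)C)cc23)c(OC)c1OC | intermediate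
18 | 2-(4-prenylphenyl)-2-[2,3,5,6-tetramethoxy-4-(1-TIPS-5-TIPSO-indol-3-yl)phenyl]-2H-azirine, racemic | N1=CC1(c1ccc(CC=C(C)C)cc1)c1c(OC)c(OC)c(-c2cn([Si](C(C)C)(C(C)C)C(C)C)c3ccc(O[Si](C(C)C)(C(C)C)C(C)C)cc23)c(OC)c1OC | intermediate
19 | 3-[2,3,5,6-tetramethoxy-4-(6-prenyl-1H-indol-3-yl)phenyl]-1-TIPS-5-(TIPS-oxy)indole | COc1c(OC)c(-c2cn([Si](C(C)C)(C(C)C)C(C)C)c3ccc(O[Si](C(C)C)(C(C)C)C(C)C)cc23)c(OC)c(OC)c1-c1c[nH]c2cc(CC=C(C)C)ccc12 | intermediate
20 | 3-[2,3,5,6-tetramethoxy-4-(6-prenyl-1H-indol-3-yl)phenyl]-1H-indol-5-ol | COc1c(OC)c(-c2c[nH]c3ccc(O)cc23)c(OC)c(OC)c1-c1c[nH]c2cc(CC=C(C)C)ccc12 | target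

**Step count**
Total: 11 steps. Longest linear sequence: 10 steps (steps 1, 2, 3, 5, 6, 7, 8, 9, 10, 11 from 5-hydroxyindole); step 4 is a one-step branch.

**Steps most likely to fail**

Step 10. The nitrenoid may undergo a 1,2-hydrogen shift towards a ketenimine and nitrile instead of cyclising, or the catalyst may be tied up by the electron-rich substrate. Fallback: indole B is attached ready-made by cross-coupling, setting out from 7 and returning at 20. Commercial 6-bromoindole F1 is N-silylated (NaH, TIPSCl, THF) to 6-bromo-1-(triisopropylsilyl)indole F2. Stille coupling with 9 (Pd(PPh3)4, DMF, 100 °C) gives 6-prenyl-1-(triisopropylsilyl)indole F3, and NBS in THF at −78 °C gives 3-bromo-6-prenyl-1-(triisopropylsilyl)indole F4. Compound 7 is lithiated as in step 5 to 11 and transmetalated with ZnCl2 to the arylzinc chloride F5. Negishi coupling of F5 with F4 (Pd2(dba)3, RuPhos, THF, 65 °C) gives the tris-silyl bis-indole F6, which TBAF in THF converts into 20.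

Step 8. Boron-to-copper transmetalation may be slow at the crowded trisubstituted alkenyl boronate, with protodeboronation or copper-induced loss of nitrogen from the product taking over. Fallback: the azide is brought in as a nucleophile, setting out from 13 and returning at 17 (this also bypasses step 7). Corey–Chaykovsky epoxidation of 13 (Me3SI, KOtBu, DMSO, rt) gives the racemic 2,2-diaryloxirane F7. Opening at the CH2 carbon with NaN3 and NH4Cl in DMF/H2O at 60 °C gives the racemic 2-azido-1,1-diarylethanol F8. Dehydration of this tertiary bis-benzylic alcohol with Burgess reagent (toluene, 50 °C) gives 17.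

Step 5. Metalation may be diverted to indole C2 (assisted by a neighbouring ring C methoxy group) or stay incomplete on the bulky biaryl. Fallback: the ring C carbanion is generated by halogen–lithium exchange before indole A is attached, setting out from 4 (with 2 and 10) and returning at 13. Compound 4 is dibrominated (NBS, 2.1 equiv, MeCN, rt) to 1,4-dibromo-2,3,5,6-tetramethoxybenzene F9. One bromine is exchanged (n-BuLi, 1.0 equiv, THF, −78 °C) to 4-bromo-2,3,5,6-tetramethoxyphenyllithium F10, which adds to 10 to give the racemic bromo carbinol F11. Dess–Martin oxidation gives the bromo ketone F12. Compound 2 is borylated at C3 ([Ir(OMe)(cod)]2, 4,4'-di-tert-butyl-2,2'-bipyridine, B2pin2, THF, 60 °C) to the indol-3-yl boronate F13. Suzuki–Miyaura coupling of F12 with F13 (Pd(OAc)2, SPhos, K3PO4, toluene/H2O, 80 °C) gives 13.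

**Further compounds**

F1 | step 10 | 6-bromoindole | Brc1ccc2cc[nH]c2c1
F2 | step 10 | 6-bromo-1-(triisopropylsilyl)indole | Brc1ccc2ccn([Si](C(C)C)(C(C)C)C(C)C)c2c1
F3 | step 10 | 6-(3-methylbut-2-en-1-yl)-1-(triisopropylsilyl)indole | CC(C)=CCc1ccc2ccn([Si](C(C)C)(C(C)C)C(C)C)c2c1
F4 | step 10 | 3-bromo-6-(3-methylbut-2-en-1-yl)-1-(triisopropylsilyl)indole | CC(C)=CCc1ccc2c(Br)cn([Si](C(C)C)(C(C)C)C(C)C)c2c1
F5 | step 10 | [2,3,5,6-tetramethoxy-4-(1-TIPS-5-TIPSO-indol-3-yl)phenyl]zinc chloride | Cl[Zn]c1c(OC)c(OC)c(-c2cn([Si](C(C)C)(C(C)C)C(C)C)c3ccc(O[Si](C(C)C)(C(C)C)C(C)C)cc23)c(OC)c1OC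
F6 | step 10 | 3-{2,3,5,6-tetramethoxy-4-[6-prenyl-1-(triisopropylsilyl)indol-3-yl]phenyl}-1-TIPS-5-(TIPS-oxy)indole | COc1c(OC)c(-c2cn([Si](C(C)C)(C(C)C)C(C)C)c3ccc(O[Si](C(C)C)(C(C)C)C(C)C)cc23)c(OC)c(OC)c1-c1cn([Si](C(C)C)(C(C)C)C(C)C)c2cc(CC=C(C)C)ccc12
F7 | step 8 | 2-(4-prenylphenyl)-2-[2,3,5,6-tetramethoxy-4-(1-TIPS-5-TIPSO-indol-3-yl)phenyl]oxirane, racemic | C1OC1(c1ccc(CC=C(C)C)cc1)c1c(OC)c(OC)c(-c2cn([Si](C(C)C)(C(C)C)C(C)C)c3ccc(O[Si](C(C)C)(C(C)C)C(C)C)cc23)c(OC)c1OC
F8 | step 8 | 2-azido-1-(4-prenylphenyl)-1-[2,3,5,6-tetramethoxy-4-(1-TIPS-5-TIPSO-indol-3-yl)phenyl]ethanol, racemic | [N-]=[N+]=NCC(O)(c1ccc(CC=C(C)C)cc1)c1c(OC)c(OC)c(-c2cn([Si](C(C)C)(C(C)C)C(C)C)c3ccc(O[Si](C(C)C)(C(C)C)C(C)C)cc23)c(OC)c1OC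
F9 | step 5 | 1,4-dibromo-2,3,5,6-tetramethoxybenzene | COc1c(Br)c(OC)c(OC)c(Br)c1OC
F10 | step 5 | 4-bromo-2,3,5,6-tetramethoxyphenyllithium | [Li]c1c(OC)c(OC)c(Br)c(OC)c1OC
F11 | step 5 | (4-bromo-2,3,5,6-tetramethoxyphenyl)(4-prenylphenyl)methanol, racemic | OC(c1ccc(CC=C(C)C)cc1)c1c(OC)c(OC)c(Br)c(OC)c1OC
F12 | step 5 | (4-bromo-2,3,5,6-tetramethoxyphenyl)(4-prenylphenyl)methanone | O=C(c1ccc(CC=C(C)C)cc1)c1c(OC)c(OC)c(Br)c(OC)c1OC
F13 | step 5 | 3-Bpin-1-(triisopropylsilyl)-5-(triisopropylsilyloxy)indole | CC1(C)OB(c2cn([Si](C(C)C)(C(C)C)C(C)C)c3ccc(O[Si](C(C)C)(C(C)C)C(C)C)cc23)OC1(C)C
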